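**Assumptions.**
- The target SMILES contains no stereocentres, so the compound is achiral and the "single enantiomer" condition is trivially met. No step in the route sets or needs stereochemistry.
- The target is a benzofuro[2,3-b]chromen-11-one. Its ring C is a chromone whose C2 is a ketene acetal carbon, bonded to both the chromone ring oxygen and the furan oxygen.
- Phloroacetophenone is assumed to form the chromene on its 4′-OH, which is para to the acetyl and not H-bonded to it.
- The less hindered hydroxyl is assumed to be protected selectively in Steps 3 and 10.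

## Retrosynthetic overview
1. Last step: remove two aryl MOM ethers.
2. Furan ring, through the C2–O bond, by the new key step: a 2′-silyloxy isoflavone undergoes F⁻-triggered 5-endo oxa-Michael cyclisation onto chromone C2, then DDQ dehydrogenation, giving the benzofuro[2,3-b]chromone.
3. Isoflavone C3–aryl bond by Suzuki coupling of a 3-iodochromone (ring C, made by DMF-DMA then I₂ from the ring-B acetophenone) with a ring-A aryl-Bpin.
4. Ring order: both dimethylpyran rings are made first (chroman on ring B from phloroacetophenone + prenal then H₂; chromene on ring A from a bromo-2,5-dimethoxyphenol + prenal). The pyranone ring C is formed second, and the furan ring last.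

## Forward route

**Step 1**
Reactants: 1 (2,4,6-trihydroxyacetophenone), 2 (3-methylbut-2-enal)
Product: 3 (1-(5,7-dihydroxy-2,2-dimethyl-2H-chromen-6-yl)ethanone)
Conditions: pyridine, 115 °C, sealed tube, 16 h
Reagents that add atoms: none beyond reactant 2
Why: Phenol–enal condensation, then oxa-6π electrocyclisation of the o-quinone methide (chromene synthesis). It closes on the non-chelated 4′-OH, so the acetyl ends up between the two OH groups.

**Step 2**
Reactants: 3
Product: 4 (1-(5,7-dihydroxy-2,2-dimethylchroman-6-yl)ethanone)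
Conditions: H₂ (1 atm), 10% Pd/C, EtOAc, rt
Reagents that add atoms: none (H₂ adds only hydrogen)
Why: Catalytic hydrogenation of the isolated chromene C=C. The chelated aryl ketone and the phenols are untouched.

**Step 3**
Reactants: 4
Product: 5 (1-(5-hydroxy-7-(methoxymethoxy)-2,2-dimethylchroman-6-yl)ethanone)
Conditions: MOMCl (1.05 equiv), i-Pr₂NEt, CH₂Cl₂, 0 °C
Reagents that add atoms: chloromethyl methyl ether, ClCOC
Why: Steric and acidity-controlled mono-protection of the 7-OH. The 5-OH is flanked by the C4 methylene and the acetyl, so it stays free and becomes the chromone ring oxygen later.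

**Step 4**
Reactants: 5
Product: 6 ((E)-3-(dimethylamino)-1-[5-hydroxy-7-(MOMO)-2,2-dimethylchroman-6-yl]prop-2-en-1-one)
Conditions: DMF-DMA, toluene, 110 °C
Reagents that add atoms: N,N-dimethylformamide dimethyl acetal, CN(C)C(OC)OC
Why: Condensation of the methyl ketone with DMF-DMA gives the enaminone.

**Step 5**
Reactants: 6
Product: 7 (3-iodochromone: 3-iodo-5-(MOMO)-chromen-4-one fused at C7–C8 to a 2,2-dimethyldihydropyran, with O on C7 and CH₂ on C8)
Conditions: I₂ (1.3 equiv), solid NaHCO₃, CH₂Cl₂, rt
Reagents that add atoms: iodine, II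
Why: The enaminone is iodinated at the α-carbon, then the free 5-OH adds and eliminates Me₂NH. This is the standard 3-iodochromone synthesis, and the ring oxygen lands on the carbon next to the CH₂-bearing carbon, as in the target.

**Step 6**
Reactants: 8 (2,5-dimethoxyphenol)
Product: 9 (4-bromo-2,5-dimethoxyphenol)
Conditions: NBS (1.0 equiv), CH₂Cl₂, −78 → 0 °C
Reagents that add atoms: N-bromosuccinimide, O=C1CCC(=O)N1Br
Why: Electrophilic aromatic bromination para to the free OH.

**Step 7**
Reactants: 9, 2 (prenal, 2 equiv)
Product: 10 (6-bromo-5,8-dimethoxy-2,2-dimethyl-2H-chromene)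
Conditions: PhB(OH)₂ (1 equiv), AcOH (cat.), toluene, reflux, Dean–Stark
Reagents that add atoms: none beyond reactant 2 (PhB(OH)₂ only mediates)
Why: Boronate-directed ortho-selective chromene annulation, by the same phenol–enal mechanism as Step 1. Only one ortho C–H is available.

**Step 8**
Reactants: 10
Product: 11 (6-bromo-2,2-dimethyl-2H-chromene-5,8-dione)
Conditions: CAN (2.5 equiv), MeCN/H₂O 3:1, 0 °C
Reagents that add atoms: water, O (the source of the quinone oxygens); CAN itself adds nothing
Why: Ceric-mediated oxidative demethylation of a hydroquinone dimethyl ether to the p-quinone.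

**Step 9**
Reactants: 11
Product: 12 (6-bromo-2,2-dimethyl-2H-chromene-5,8-diol)
Conditions: Na₂S₂O₄, THF/H₂O, rt, then immediately used
Reagents that add atoms: none
Why: Dithionite reduction of the quinone to the hydroquinone.

**Step 10**
Reactants: 12
Product: 13 (6-bromo-8-(MOMO)-2,2-dimethyl-2H-chromen-5-ol)
Conditions: MOMCl (1.0 equiv), i-Pr₂NEt, CH₂Cl₂, −20 °C
Reagents that add atoms: ClCOC
Why: The 5-OH, flanked by Br and the peri vinyl group, is far more hindered than the 8-OH, so MOM goes on C8-O.

**Step 11**
Reactants: 13
Product: 14 (6-bromo-8-(MOMO)-5-(triisopropylsilyloxy)-2,2-dimethyl-2H-chromene)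
Conditions: TIPSOTf, 2,6-lutidine, CH₂Cl₂, 0 °C
Reagents that add atoms: triisopropylsilyl triflate, CC(C)[Si](OS(=O)(=O)C(F)(F)F)(C(C)C)C(C)C
Why: The hindered phenol is masked as a robust silyl ether. It survives Suzuki conditions and is removed orthogonally to the MOM groups later.

**Step 12**
Reactants: 14
Product: 15 (2-[8-(MOMO)-2,2-dimethyl-5-(TIPSO)-2H-chromen-6-yl]-Bpin)
Conditions: B₂pin₂, Pd₂(dba)₃/XPhos, KOAc, dioxane, 100 °C
Reagents that add atoms: bis(pinacolato)diboron, CC1(C)OB(OC1(C)C)B1OC(C)(C)C(C)(C)O1
Why: Miyaura borylation. A Buchwald ligand copes with the ortho-OTIPS, and no organolithium is used, which avoids retro-Brook silyl migration.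

**Step 13**
Reactants: 7, 15
Product: 16 (isoflavone: chromone C3 bonded to ring-A C6, with 5′-OTIPS and 8′-OMOM on ring A)
Conditions: Pd(PPh₃)₄ (5 mol%), 2 M aq. Na₂CO₃, DME, 80 °C
Reagents that add atoms: none
Why: Suzuki–Miyaura coupling of a 3-iodochromone with an arylboronate, the standard isoflavone synthesis.

**Step 14**
Reactants: 16
Product: 17 (bis-MOM ether of the target)
Conditions: (i) TBAF (1.2 equiv), THF, rt, 1 h; (ii) same pot, DDQ (1.5 equiv), 1,4-dioxane, 50 °C
Reagents that add atoms: none (silyl group lost; DDQ only accepts hydrogen)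
Why: Proposed new method: dehydrogenative oxa-annulation of a 2′-hydroxyisoflavone at chromone C2–H. F⁻ unmasks the ring-A phenoxide, which adds to C2 of the chromone (the β-carbon of a vinylogous ester).
- This is a 5-endo oxa-Michael addition that gives the cis-fused benzofuro[2,3-b]chromanone. It also equilibrates through C2–O1 ring opening with the 3-(2-hydroxyaroyl)benzofuran. The chromone ring reforms by 6-endo oxa-Michael, as in flavanone formation from 2′-hydroxychalcones.
- DDQ abstracts the hydride from the doubly oxygenated acetal C2–H of the small population of the dihydro compound, forming a dioxocarbenium ion. Loss of the acidic C3–H (α to C=O and benzylic) then gives the C2=C3 ketene acetal of ring C.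
- Oxidation drains the network by Curtin–Hammett control, and the transient stereocentres are destroyed.
- Closest known reactions: oxa-Michael cyclisation of 2′-hydroxychalcones to flavanones, DDQ dehydrogenation of flavanones, and C2 ring-opening equilibria of chromones.
- Desilylation and cyclisation come first, and the oxidant acts only once ring A is an aryl ether. All ortho and para positions of the phenoxide are substituted, which limits DDQ attack on ring A.

**Step 15**
Reactants: 17
Product: 18 (Formosanatin D)
Conditions: ZnBr₂ (5 equiv), n-PrSH (10 equiv), CH₂Cl₂, 0 °C → rt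
Reagents that add atoms: none
Why: Mild Lewis-acid/thiol cleavage of both aryl MOM ethers (the peri one is easy), leaving the chromene and the vinylogous-carbonate ring C intact. This gives the free 8′-OH and the peri 5-OH.

## Compound list
1 | 2,4,6-trihydroxyacetophenone | CC(=O)c1c(O)cc(O)cc1O | starting material
2 | 3-methylbut-2-enal (prenal) | CC(C)=CC=O | starting material
3 | 1-(5,7-dihydroxy-2,2-dimethyl-2H-chromen-6-yl)ethanone | CC(=O)c1c(O)cc2OC(C)(C)C=Cc2c1O | intermediate
4 | 1-(5,7-dihydroxy-2,2-dimethylchroman-6-yl)ethanone | CC(=O)c1c(O)cc2OC(C)(C)CCc2c1O | intermediate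
5 | 1-(5-hydroxy-7-(MOMO)-2,2-dimethylchroman-6-yl)ethanone | CC(=O)c1c(OCOC)cc2OC(C)(C)CCc2c1O | intermediate
6 | enaminone of 5 | CN(C)/C=C/C(=O)c1c(OCOC)cc2OC(C)(C)CCc2c1O | intermediate
7 | 3-iodo-5-(MOMO)-chromone fused to a 2,2-dimethyldihydropyran | O=c1c(I)coc2c1c(OCOC)cc1OC(C)(C)CCc12 | intermediate
8 | 2,5-dimethoxyphenol | COc1ccc(OC)c(O)c1 | starting material
9 | 4-bromo-2,5-dimethoxyphenol | Oc1cc(OC)c(Br)cc1OC | intermediate
10 | 6-bromo-5,8-dimethoxy-2,2-dimethyl-2H-chromene | CC1(C)C=Cc2c(OC)c(Br)cc(OC)c2O1 | intermediate
11 | 6-bromo-2,2-dimethyl-2H-chromene-5,8-dione | CC1(C)C=CC2=C(O1)C(=O)C=C(Br)C2=O | intermediate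
12 | 6-bromo-2,2-dimethyl-2H-chromene-5,8-diol | CC1(C)C=Cc2c(O)c(Br)cc(O)c2O1 | intermediate
13 | 6-bromo-8-(MOMO)-2,2-dimethyl-2H-chromen-5-ol | CC1(C)C=Cc2c(O)c(Br)cc(OCOC)c2O1 | intermediate
14 | 6-bromo-8-(MOMO)-5-(TIPSO)-2,2-dimethyl-2H-chromene | CC1(C)C=Cc2c(O[Si](C(C)C)(C(C)C)C(C)C)c(Br)cc(OCOC)c2O1 | intermediate
15 | aryl-Bpin of 14 (Br replaced by Bpin) | CC1(C)C=Cc2c(O[Si](C(C)C)(C(C)C)C(C)C)c(B3OC(C)(C)C(C)(C)O3)cc(OCOC)c2O1 | intermediate
16 | 2′-TIPSO-isoflavone (Suzuki product) | O=c1c(-c2c(O[Si](C(C)C)(C(C)C)C(C)C)c3C=CC(C)(C)Oc3c(OCOC)c2)coc2c1c(OCOC)cc1OC(C)(C)CCc12 | intermediate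
17 | bis-MOM Formosanatin D | CC1(C)C=Cc2c(c(OCOC)cc3c2oc2oc4c5c(cc(OCOC)c4c(=O)c23)OC(C)(C)CC5)O1 | intermediate
18 | Formosanatin D | CC1(C)C=Cc2c(c(O)cc3c2oc2oc4c5c(cc(O)c4c(=O)c23)OC(C)(C)CC5)O1 | target

## Totals
- Total steps: 15 (ring-B branch 5, ring-A branch 7, then coupling, key annulation and deprotection).
- Longest linear sequence: 10 steps (8 → 9 → 10 → 11 → 12 → 13 → 15 → 16 → 17 → 18).

## Three steps most likely to fail
1. **Step 14 (the proposed new method).** The 5-endo oxa-Michael step may stall, or DDQ may dehydrogenate the ring-B chroman or attack the chromene.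
   Fallback (known chemistry, different approach): build ring C last by SNAr. C3-aroylate a ring-A benzofuran-2(3H)-one (made from the o-hydroxyphenylacetic acid) with the ring-B salicyloyl chloride, convert it to the 2-triflyloxybenzofuran with Tf₂O, and close the pyranone with K₂CO₃ in DMF.
2. **Step 10 (mono-MOM of the hydroquinone).** Bis-protection or poor selectivity would ruin the orthogonal f-OTIPS/c-OMOM pattern.
   Fallback: start from hydroquinone mono-allyl ether. Install MOM, then ortho-directed hydroxylation (BuLi, B(OMe)₃, H₂O₂), para-bromination and prenal chromene formation. Use the O-allyl group in place of TIPS and remove it with Pd(PPh₃)₄/morpholine before Step 14.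
3. **Step 3 (regioselective mono-MOM on ring B).** Poor selectivity between the 5- and 7-OH would give the wrong chromone regioisomer in Step 5.
   Fallback: make the chromone first from 4′-O-prenyl phloroacetophenone, whose 2′,6′-diOH are equivalent. Then set the angular ring by Claisen rearrangement of the 7-O-prenyl group to C8 (separating C6/C8 isomers) and acid-mediated hydroalkoxylation to the 2,2-dimethylchroman.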